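The numbers of this flask are assumed; the run is a simulation.

Take the substrate charge as the unit: substrate, target and isomer are then fractions of one, and the coupling partner stands at 1.20 of that unit.

in all of them: capture agent 8.00 mM; time 6.0 d
- theta: substrate 0.40 M; coupling partner 0.480 M (fed, over 4.0 d); all else is in the flask from the start; the feed brings no volume worth counting
- zeta: substrate 0.40 M (fed, over 4.0 d); coupling partner 0.480 M; all else is in the flask from the start; the feed brings no volume worth counting
- epsilon: substrate 0.40 M; coupling partner 0.480 M; everything together at the start

1. which flask leads in amount of target, in percent of the substrate charged ("all alike" within 1.5 percentage points) (theta / zeta / epsilon / all alike)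
2. how much target is there at the end, in percent of the substrate charged: theta
3. how much target is there at the end, in percent of the substrate charged: zeta
4. how much target is there at the end, in percent of the substrate charged: epsilon

- what is said of target includes crystals
- crystals is a solid; its amount is given per volume of the solution
- run time (theta): 6.0 d

    coupling partner + loose pair → isomer of the product (k1 = 1830 /M/h)
    coupling partner → decomposed reagent (k2 = 0.0131 /h)
    coupling partner + tight pair → target (k3 = 2440 /M/h)
    tight pair ⇌ loose pair (K4 = 0.14, k4 = 2.07 /h)
    capture agent + tight pair → trapped intermediate (k5 = 0.0995 /M/h)
    crystals ⇌ target, rate k6*(cs6 - [target]) while solid is left; crystals form when [target] > cs6 (cs6 = 4.4 mM, k6 = 0.376 /h)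
    substrate ⇌ tight pair (K7 = 6.55 × 10⁻⁴, k7 = 0.212 /h)

*What can go wrong in zeta, where the substrate is fed slowly?* The coupling partner waits in the flask, and it decomposes on its own with a half-life of 2.20 d. Coupling and decomposition race for it.

*Where is the zero of your scale?* At the even race. I divide the partner's decay at full charge, per hour, by the substrate supply per hour, which gives the race number 1.51. If this number is near nought, the whole partner charge reaches coupling. At one, the even race, a share of 0.693 does. The general share is ln(1 + race number) divided by the race number. It comes from balancing a steady demand against a proportional loss, hour by hour, until the partner is gone.

*And zeta?* Its race number stands above one, so decay outruns the supply at the start. The surviving share is 60.9 %, which covers 73.1 % of the substrate.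

*But does substrate couple the moment it drops in?* No. It opens to the tight pair with a forward lifetime of 4.72 h, but the tight pair also closes again, at 324 /h against coupling at 586 /h with the partner taken at 0.240 M, my rough mean. Counting those returns, the lifetime is about 7.32 h, so about 7.63 % of the charge stands waiting. I subtract that and commit to 65.5 % for zeta.

*And epsilon?* There is no feed, so the substrate's forward lifetime serves as the supply time. The race number falls to 0.0742, below one. The surviving partner covers more than the unit, so I cap the yield at 100 %.

*Theta?* There the substrate waits for the partner, so this number is not built for it, and I leave theta to the forecast.

The forecast names epsilon as leader and gives theta 96.7 % (95 % to 98 %), zeta 64 % (59 % to 69 %) and epsilon 98 % (96.5 % to 99 %). Its zeta lies below mine and its epsilon too. On zeta it says: “Feeding the substrate slowly leaves the partner sitting for days and decomposing”.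

The simulation puts epsilon ahead, with theta at 96.2 %, zeta at 66.5 % and epsilon at 99.0 %.

In zeta, the decomposed reagent at 6.00 d is 0.212 M, or 44.1 % of the partner charge, where the race number gave 39.1 %. The neighbouring flask is epsilon with 0.68 M of substrate, which leaves 0.706 equiv of partner. Its race number, on the substrate's forward lifetime, is 0.0436, so the reckoning gives 69.1 %, below the cap. There the coupling partner, the limiting reagent, stands at 0 % at 6.00 d, the substrate at 32.7 %, and the target at 66.8 %.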